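**Strategy.** The 14-membered carbocycle (C1–C14) is opened at C9–C10, a bond flanked by two allyl units: C9 belongs to the 2-substituted allyl C9–C8(=C19H2), whose two CH2 ends are equivalent, and C10 to the C10–C11=C12 unit. Nickel(0) couples the two primary allylic bromides head to head, so one operation closes the macrocycle onto the finished δ-lactone (C1–C3/C15–C16) and leaves the C8 methylene and the 11E olefin in place. The cyclisation substrate is an open-chain hydroxy lactone bis(allyl bromide) (7-OTBS, free 4-OH), built from (R)-limonene by ozonolysis, Claisen rearrangement, CBS reduction and epoxy-acid lactonisation; epoxidation and desilylation finish the synthesis.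

Key step: step 20

Remarks on the chemistry:
- Locants follow cembrane numbering: ring C1–C14; C15/C16/C17 = lactone α-carbon, carbonyl carbon, α-methyl; C18 on C4; C19 = CH2 on C8; C20 on C12. "16,3-olide" is the δ-lactone from C16 to the oxygen on C3. Open-chain compounds are named as 9,10-seco-cembranes where that is shorter.
- The target is 1R,3R,4S,7R,11S,12S,15S. Compounds 32 and 34 carry the same configurations at C1, C3, C4, C7 and C15, and 11E.
- Assumption: hydroboration of the isopropenyl group is not face-selective. C15 is therefore carried as a pair of epimers (no C15 descriptor in the SMILES) from 2 to 28 and is made uniform in step 17.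

Step 1
Reactants: 1 (R)-(+)-limonene
Product: 3 2-[(1R)-4-methylcyclohex-3-en-1-yl]propan-1-ol (C15 epimers), via B-alkyl-9-BBN adduct 2 (not isolated)
Conditions: 9-BBN, THF, 0 °C → rt; then aq. NaOH, 30% H2O2, 0 °C → rt
Reagents that add atoms: hydrogen peroxide (OO)
Why: Anti-Markovnikov hydroboration–oxidation with 9-BBN is selective for the 1,1-disubstituted isopropenyl olefin over the trisubstituted ring olefin, and the new C15 centre, formed without control, is corrected in step 17.

Step 2
Reactants: 3 2-[(1R)-4-methylcyclohex-3-en-1-yl]propan-1-ol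
Product: 4 2-[(1R)-4-methylcyclohex-3-en-1-yl]propanoic acid (C15 epimers)
Conditions: TEMPO (cat.), PhI(OAc)2, MeCN/H2O, rt
Reagents that add atoms: water (O)
Why: The TEMPO/iodine(III) oxidation takes the primary alcohol through the aldehyde hydrate to the acid and leaves the trisubstituted olefin alone.

Step 3
Reactants: 4 2-[(1R)-4-methylcyclohex-3-en-1-yl]propanoic acid
Product: 5 methyl 2-[(1R)-4-methylcyclohex-3-en-1-yl]propanoate (C15 epimers)
Conditions: MeI, K2CO3, DMF, rt
Reagents that add atoms: iodomethane (CI)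
Why: Carboxylate O-alkylation (SN2) gives the methyl ester that masks C16 until the saponification of step 15.

Step 4
Reactants: 5 methyl 2-[(1R)-4-methylcyclohex-3-en-1-yl]propanoate
Product: 8 methyl (3R)-3-(2,2-dimethoxyethyl)-2-methyl-6-oxoheptanoate (C15 epimers), via methoxy hydroperoxide aldehyde 6 (not isolated), via methoxy hydroperoxide acetal 7 (not isolated)
Conditions: O3, CH2Cl2/MeOH, −78 °C; TsOH·H2O (cat.), → rt; NaHCO3, then Me2S, rt
Reagents that add atoms: ozone ([O-][O+]=O); methanol (CO)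
Why: Unsymmetrical ozonolysis in methanol (Criegee cleavage, the carbonyl oxide on the more substituted carbon being trapped as the methoxy hydroperoxide), acid-catalysed acetalisation of the free C3 aldehyde and sulfide reduction differentiate the C3 and C12 carbonyl groups in one pot.

Step 5
Reactants: 8 methyl (3R)-3-(2,2-dimethoxyethyl)-2-methyl-6-oxoheptanoate; 9 triethyl phosphonoacetate
Product: 10 1-ethyl 8-methyl (2E,6R)-6-(2,2-dimethoxyethyl)-3,7-dimethyloct-2-enedioate (C15 epimers)
Conditions: NaH, THF, 0 → 50 °C; chromatographic removal of the minor 11Z isomer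
Reagents that add atoms: none
Why: Horner–Wadsworth–Emmons olefination of the methyl ketone should favour the E enoate (ester anti to the longer chain), and the conjugated ester keeps C11=C12 inert to the epoxidation of step 14.

Step 6
Reactants: 10 1-ethyl 8-methyl (2E,6R)-6-(2,2-dimethoxyethyl)-3,7-dimethyloct-2-enedioate
Product: 11 1-ethyl 8-methyl (2E,6R)-3,7-dimethyl-6-(2-oxoethyl)oct-2-enedioate (C15 epimers)
Conditions: TsOH·H2O (cat.), acetone/H2O, rt
Reagents that add atoms: water (O)
Why: Acid-catalysed acetal hydrolysis frees the C3 aldehyde under conditions that leave both esters untouched.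

Step 7
Reactants: 11 1-ethyl 8-methyl (2E,6R)-3,7-dimethyl-6-(2-oxoethyl)oct-2-enedioate; 12 isopropenylmagnesium bromide
Product: 13 1-ethyl 8-methyl (2E,6R)-6-(2-hydroxy-3-methylbut-3-en-1-yl)-3,7-dimethyloct-2-enedioate (C3 and C15 epimers)
Conditions: THF, −78 °C; AcOH quench at −78 °C; crude product used at once
Reagents that add atoms: none
Why: Grignard 1,2-addition at −78 °C is selective for the aldehyde over the hindered saturated ester and the β,β-disubstituted enoate, and the configuration of the C3 carbinol is irrelevant because C3 becomes sp2 in step 8.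

Step 8
Reactants: 13 1-ethyl 8-methyl (2E,6R)-6-(2-hydroxy-3-methylbut-3-en-1-yl)-3,7-dimethyloct-2-enedioate; 14 butyl vinyl ether
Product: 16 1-ethyl 8-methyl (2E,6R)-3,7-dimethyl-6-[(2E)-3-methyl-6-oxohex-2-en-1-yl]oct-2-enedioate (C15 epimers), via allyl vinyl ether 15 (not isolated)
Conditions: Pd(OCOCF3)2/4,7-diphenyl-1,10-phenanthroline (cat.), Et3N, neat 14, 40 °C; evaporate; toluene, 150 °C (sealed tube)
Reagents that add atoms: none
Why: Palladium(II)-catalysed transfer vinylation followed by a thermal Claisen [3,3] rearrangement through a chair transition state with the C2 chain equatorial forms C5–C6, should give the 3E trisubstituted olefin, and ends at the C7 aldehyde, the one carbonyl group more electrophilic than the esters.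

Step 9
Reactants: 17 2-bromoprop-2-en-1-ol
Product: 18 [(2-bromoprop-2-en-1-yl)oxy](tert-butyl)dimethylsilane
Conditions: TBSCl, imidazole, CH2Cl2, 0 °C → rt
Reagents that add atoms: tert-butyldimethylsilyl chloride (CC(C)(C)[Si](C)(C)Cl)
Why: Imidazole-promoted silylation of the primary alcohol gives the vinyl bromide that will supply C8, C9 and C19.

Step 10
Reactants: 18 [(2-bromoprop-2-en-1-yl)oxy](tert-butyl)dimethylsilane; 16 1-ethyl 8-methyl (2E,6R)-3,7-dimethyl-6-[(2E)-3-methyl-6-oxohex-2-en-1-yl]oct-2-enedioate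
Product: 20 10-ethyl 16-methyl (1R,3E,11E)-9-(TBSO)-7-hydroxy-9,10-seco-cembra-3,8(19),11-triene-10,16-dioate (C7 and C15 epimers), via 2-lithioallyl silyl ether 19 (not isolated)
Conditions: 18, t-BuLi (2 equiv), Et2O, −78 °C; then 16, −78 °C; AcOH quench
Reagents that add atoms: none
Why: Bromine–lithium exchange gives the 2-lithioallyl ether, which adds 1,2 to the aldehyde at −78 °C far faster than to either ester, and the C7 configuration is fixed two steps later.

Step 11
Reactants: 20 C7 carbinol diester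
Product: 21 10-ethyl 16-methyl (1R,3E,11E)-9-(TBSO)-7-oxo-9,10-seco-cembra-3,8(19),11-triene-10,16-dioate (C15 epimers)
Conditions: Dess–Martin periodinane, CH2Cl2, 0 °C → rt
Reagents that add atoms: none
Why: Dess–Martin oxidation of the secondary allylic alcohol gives the α-substituted vinyl ketone needed for a reagent-controlled reduction.

Step 12
Reactants: 21 C7 enone diester
Product: 22 10-ethyl 16-methyl (1R,3E,7R,11E)-9-(TBSO)-7-hydroxy-9,10-seco-cembra-3,8(19),11-triene-10,16-dioate (C15 epimers)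
Conditions: (S)-2-methyl-CBS-oxazaborolidine (0.2 equiv), catecholborane, toluene, −78 °C; aqueous work-up
Reagents that add atoms: none
Why: In the Corey–Bakshi–Shibata reduction the (S)-oxazaborolidine treats the α-branched alkenyl group as the large substituent and delivers hydride to give the 7R alcohol, while catecholborane leaves esters and olefins untouched.

Step 13
Reactants: 22 (7R)-allylic alcohol diester
Product: 23 10-ethyl 16-methyl (1R,3E,7R,11E)-7,9-bis(TBSO)-9,10-seco-cembra-3,8(19),11-triene-10,16-dioate (C15 epimers)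
Conditions: TBSOTf, 2,6-lutidine, CH2Cl2, −78 → 0 °C
Reagents that add atoms: tert-butyldimethylsilyl trifluoromethanesulfonate (CC(C)(C)[Si](C)(C)OS(=O)(=O)C(F)(F)F)
Why: Silyl triflate/lutidine silylation protects the hindered secondary allylic alcohol as the TBS ether that stays until the last step.

Step 14
Reactants: 23 bis-TBS triene diester
Product: 24 10-ethyl 16-methyl (1R,3S,4S,7R,11E)-7,9-bis(TBSO)-3,4-epoxy-9,10-seco-cembra-8(19),11-diene-10,16-dioate (C15 epimers)
Conditions: L-fructose-derived Shi ketone (0.3 equiv), Oxone, K2CO3, Bu4NHSO4 (cat.), MeCN/DMM–aq. borate buffer (pH 10.5), 0 °C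
Reagents that add atoms: potassium peroxymonosulfate ([K+].[O-]S(=O)(=O)OO)
Why: Shi epoxidation (spiro transition state) with the enantiomer of the common D-fructose-derived ketone should oxidise the only electron-rich trisubstituted olefin, C3=C4, on the face that gives 3S,4S, the enoate and the oxygen-flanked 1,1-disubstituted olefin being too electron-poor to compete.

Step 15
Reactants: 24 (3S,4S)-epoxy diester
Product: 26 (1R,3R,4S,7R,11E)-7,9-bis(TBSO)-4-hydroxy-9,10-seco-cembra-8(19),11-dien-16,3-olid-10-oic acid (C15 epimers), via epoxy dicarboxylate dilithium salt 25 (not isolated)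
Conditions: LiOH·H2O, THF/MeOH/H2O, 55 °C; 1 M HCl to pH 3–4, 0 °C; PPTS (cat.), CH2Cl2, rt
Reagents that add atoms: lithium hydroxide ([Li+].[OH-])
Why: Saponification of both esters unmasks the C16 carboxylate, which opens the epoxide by 6-exo-tet SN2 attack at the secondary carbon C3 with inversion (C3 becomes R, C4 keeps its oxygen and stays S), so that acidification should give the δ-lactone with the free tertiary alcohol and the C10 acid.

Step 16
Reactants: 26 hydroxy lactone acid
Product: 28 (1R,3R,4S,7R,11E)-7,9-bis(TBSO)-4,10-dihydroxy-9,10-seco-cembra-8(19),11-dien-16,3-olide (C15 epimers), via mixed carbonic anhydride 27 (not isolated)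
Conditions: i-BuOCOCl, N-methylmorpholine, THF, −15 °C; then NaBH4, H2O, 0 °C
Reagents that add atoms: none
Why: Activation of the conjugated acid as a mixed carbonic anhydride and borohydride 1,2-reduction should give the E allylic alcohol under conditions too mild to reduce the δ-lactone.

Step 17
Reactants: 28 hydroxy lactone allylic alcohol (C15 epimers)
Product: 29 (1R,3R,4S,7R,15S,11E)-7,9-bis(TBSO)-4,10-dihydroxy-9,10-seco-cembra-8(19),11-dien-16,3-olide
Conditions: DBU, toluene, 70 °C; chromatography, minor epimer resubmitted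
Reagents that add atoms: none
Why: Base-mediated epimerisation through the lactone enolate should converge the C15 epimers on the thermodynamic 15S isomer, in which the C15 methyl is trans to the C1 chain and all three ring substituents are equatorial.

Step 18
Reactants: 29 (15S)-bis-TBS hydroxy lactone
Product: 30 (1R,3R,4S,7R,15S,11E)-7-(TBSO)-4,9,10-trihydroxy-9,10-seco-cembra-8(19),11-dien-16,3-olide
Conditions: HF·pyridine, pyridine, THF, 0 °C
Reagents that add atoms: none
Why: Buffered HF·pyridine should cleave the unhindered primary allylic TBS ether at C9 much faster than the secondary one at C7.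

Step 19
Reactants: 30 lactone 9,10-diol
Product: 32 (1R,3R,4S,7R,15S,11E)-9,10-dibromo-7-(TBSO)-4-hydroxy-9,10-seco-cembra-8(19),11-dien-16,3-olide, via bis-mesylate 31 (not isolated)
Conditions: MsCl, Et3N, THF, −40 °C; then LiBr, THF, −40 → 0 °C
Reagents that add atoms: lithium bromide ([Li+].[Br-])
Why: Mesylation of the two primary allylic alcohols (the tertiary 4-OH is inert at −40 °C) and SN2 displacement by bromide should give both allylic bromides without allylic transposition or loss of the 11E geometry.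

Step 20
Reactants: 32 lactone bis(allyl bromide)
Product: 34 (1R,3R,4S,7R,15S,11E)-7-(TBSO)-4-hydroxycembra-8(19),11-dien-16,3-olide, via bis-allylnickel chelate 33 (not isolated)
Conditions: Ni(cod)2 (3 equiv), degassed DMF, 45 °C, syringe-pump addition of 32 over 12 h (final ≤ 2 mM)
Reagents that add atoms: none
Why: Nickel(0) adds oxidatively to both allylic C–Br bonds, the allylnickel bromides collapse in the polar solvent to a chelated bis(η3-allyl)nickel species and NiBr2, and reductive elimination between the two primary termini forms C9–C10. The closest known reaction type is the nickel(0)-mediated intramolecular reductive coupling of bis-allylic bromides to macrocyclic 1,5-dienes. The 14-membered ring C1–C14 is closed by this C(sp3)–C(sp3) reductive elimination within the nickelacycle, a head-to-head (primary to primary) closure run under high dilution by slow addition to suppress intermolecular coupling. No stereocentre is formed, C1, C3, C4, C7 and C15 lie away from the reacting carbons, and the lactone, the tertiary alcohol and the silyl ether are inert to allylnickel halides. Head-to-head regioselectivity is needed and is secured by the substrate: the C9–C8–C19 allyl has two identical CH2 termini, so that either one gives the same exocyclic methylene, and the C10–C11–C12 allyl couples at its unhindered primary carbon and not at the fully substituted C12. The 11E geometry is also needed; the E (syn) form of the trisubstituted allyl is the more stable one, but syn–anti exchange on nickel can erode it, so the E/Z ratio of the product has to be checked.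

Step 21
Reactants: 34 macrocyclic diene lactone
Product: 35 (1R,3R,4S,7R,11S,12S,15S)-7-(TBSO)-11,12-epoxy-4-hydroxycembr-8(19)-en-16,3-olide
Conditions: L-fructose-derived Shi ketone (0.3 equiv), Oxone, K2CO3, Bu4NHSO4 (cat.), MeCN/DMM–aq. borate buffer (pH 10.5), 0 °C
Reagents that add atoms: potassium peroxymonosulfate ([K+].[O-]S(=O)(=O)OO)
Why: In this Shi epoxidation the dioxirane should attack the electron-rich trisubstituted 11,12-olefin in preference to the 1,1-disubstituted C8=C19 with its allylic silyl ether, and the same ketone enantiomer as in step 14 should set 11S,12S through the spiro transition state.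

Step 22
Reactants: 35 epoxy lactone TBS ether
Product: 36 (1R,3R,4S,7R,11S,12S,15S)-11,12-epoxy-4,7-dihydroxycembr-8(19)-en-16,3-olide (CNP0262409.1)
Conditions: TBAF, AcOH, THF, 0 °C → rt
Reagents that add atoms: none
Why: Fluoride-mediated desilylation buffered with acetic acid should free the 7-hydroxyl without opening the epoxide or the lactone.

**Compound list**

1 | (R)-(+)-limonene | CC1=CC[C@@H](CC1)C(C)=C | starting material
2 | B-{2-[(1R)-4-methylcyclohex-3-en-1-yl]propyl}-9-borabicyclo[3.3.1]nonane (C15 epimers) | CC1=CC[C@@H](CC1)C(C)CB1C2CCCC1CCC2 | intermediate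
3 | 2-[(1R)-4-methylcyclohex-3-en-1-yl]propan-1-ol, (4R)-p-menth-1-en-9-ol (C15 epimers) | CC1=CC[C@@H](CC1)C(C)CO | intermediate
4 | 2-[(1R)-4-methylcyclohex-3-en-1-yl]propanoic acid (C15 epimers) | CC1=CC[C@@H](CC1)C(C)C(O)=O | intermediate
5 | methyl 2-[(1R)-4-methylcyclohex-3-en-1-yl]propanoate (C15 epimers) | CC1=CC[C@@H](CC1)C(C)C(=O)OC | intermediate
6 | methyl (3R)-6-hydroperoxy-6-methoxy-2-methyl-3-(2-oxoethyl)heptanoate (epimers at C2 and C6) | O=CC[C@@H](CCC(C)(OC)OO)C(C)C(=O)OC | intermediate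
7 | methyl (3R)-3-(2,2-dimethoxyethyl)-6-hydroperoxy-6-methoxy-2-methylheptanoate (epimers at C2 and C6) | COC(OC)C[C@@H](CCC(C)(OC)OO)C(C)C(=O)OC | intermediate
8 | methyl (3R)-3-(2,2-dimethoxyethyl)-2-methyl-6-oxoheptanoate (C15 epimers) | COC(OC)C[C@@H](CCC(C)=O)C(C)C(=O)OC | intermediate
9 | triethyl phosphonoacetate | CCOC(=O)CP(=O)(OCC)OCC | starting material
10 | 1-ethyl 8-methyl (2E,6R)-6-(2,2-dimethoxyethyl)-3,7-dimethyloct-2-enedioate (C15 epimers) | COC(OC)C[C@@H](CC/C(C)=C/C(=O)OCC)C(C)C(=O)OC | intermediate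
11 | 1-ethyl 8-methyl (2E,6R)-3,7-dimethyl-6-(2-oxoethyl)oct-2-enedioate (C15 epimers) | O=CC[C@@H](CC/C(C)=C/C(=O)OCC)C(C)C(=O)OC | intermediate
12 | isopropenylmagnesium bromide (prop-1-en-2-ylmagnesium bromide) | CC(=C)[Mg]Br | starting material
13 | 1-ethyl 8-methyl (2E,6R)-6-(2-hydroxy-3-methylbut-3-en-1-yl)-3,7-dimethyloct-2-enedioate (C3 and C15 epimers) | CC(=C)C(O)C[C@@H](CC/C(C)=C/C(=O)OCC)C(C)C(=O)OC | intermediate
14 | butyl vinyl ether | C=COCCCC | starting material
15 | 1-ethyl 8-methyl (2E,6R)-6-[2-(ethenyloxy)-3-methylbut-3-en-1-yl]-3,7-dimethyloct-2-enedioate (C3 and C15 epimers) | CC(=C)C(OC=C)C[C@@H](CC/C(C)=C/C(=O)OCC)C(C)C(=O)OC | intermediate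
16 | 1-ethyl 8-methyl (2E,6R)-3,7-dimethyl-6-[(2E)-3-methyl-6-oxohex-2-en-1-yl]oct-2-enedioate (C15 epimers) | O=CCC/C(C)=C/C[C@@H](CC/C(C)=C/C(=O)OCC)C(C)C(=O)OC | intermediate
17 | 2-bromoprop-2-en-1-ol | OCC(Br)=C | starting material
18 | [(2-bromoprop-2-en-1-yl)oxy](tert-butyl)dimethylsilane | CC(C)(C)[Si](C)(C)OCC(Br)=C | intermediate
19 | {3-[(tert-butyldimethylsilyl)oxy]prop-1-en-2-yl}lithium | [Li]C(=C)CO[Si](C)(C)C(C)(C)C | intermediate
20 | 10-ethyl 16-methyl (1R,3E,11E)-9-(tert-butyldimethylsilyloxy)-7-hydroxy-9,10-seco-cembra-3,8(19),11-triene-10,16-dioate (C7 and C15 epimers) | CC(C)(C)[Si](C)(C)OCC(=C)C(O)CC/C(C)=C/C[C@@H](CC/C(C)=C/C(=O)OCC)C(C)C(=O)OC | intermediate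
21 | 10-ethyl 16-methyl (1R,3E,11E)-9-(tert-butyldimethylsilyloxy)-7-oxo-9,10-seco-cembra-3,8(19),11-triene-10,16-dioate (C15 epimers) | CC(C)(C)[Si](C)(C)OCC(=C)C(=O)CC/C(C)=C/C[C@@H](CC/C(C)=C/C(=O)OCC)C(C)C(=O)OC | intermediate
22 | 10-ethyl 16-methyl (1R,3E,7R,11E)-9-(tert-butyldimethylsilyloxy)-7-hydroxy-9,10-seco-cembra-3,8(19),11-triene-10,16-dioate (C15 epimers) | CC(C)(C)[Si](C)(C)OCC(=C)[C@H](O)CC/C(C)=C/C[C@@H](CC/C(C)=C/C(=O)OCC)C(C)C(=O)OC | intermediate
23 | 10-ethyl 16-methyl (1R,3E,7R,11E)-7,9-bis(tert-butyldimethylsilyloxy)-9,10-seco-cembra-3,8(19),11-triene-10,16-dioate (C15 epimers) | CC(C)(C)[Si](C)(C)OCC(=C)[C@H](O[Si](C)(C)C(C)(C)C)CC/C(C)=C/C[C@@H](CC/C(C)=C/C(=O)OCC)C(C)C(=O)OC | intermediate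
24 | 10-ethyl 16-methyl (1R,3S,4S,7R,11E)-7,9-bis(tert-butyldimethylsilyloxy)-3,4-epoxy-9,10-seco-cembra-8(19),11-diene-10,16-dioate (C15 epimers) | CC(C)(C)[Si](C)(C)OCC(=C)[C@H](O[Si](C)(C)C(C)(C)C)CC[C@]1(C)O[C@H]1C[C@@H](CC/C(C)=C/C(=O)OCC)C(C)C(=O)OC | intermediate
25 | dilithium (1R,3S,4S,7R,11E)-7,9-bis(tert-butyldimethylsilyloxy)-3,4-epoxy-9,10-seco-cembra-8(19),11-diene-10,16-dioate (C15 epimers) | [Li+].[Li+].CC(C)(C)[Si](C)(C)OCC(=C)[C@H](O[Si](C)(C)C(C)(C)C)CC[C@]1(C)O[C@H]1C[C@@H](CC/C(C)=C/C([O-])=O)C(C)C([O-])=O | intermediate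
26 | (1R,3R,4S,7R,11E)-7,9-bis(tert-butyldimethylsilyloxy)-4-hydroxy-9,10-seco-cembra-8(19),11-dien-16,3-olid-10-oic acid (C15 epimers) | CC(C)(C)[Si](C)(C)OCC(=C)[C@H](O[Si](C)(C)C(C)(C)C)CC[C@](C)(O)[C@H]1C[C@@H](CC/C(C)=C/C(O)=O)C(C)C(=O)O1 | intermediate
27 | mixed anhydride of 26 with isobutyl hydrogen carbonate (C15 epimers) | CC(C)(C)[Si](C)(C)OCC(=C)[C@H](O[Si](C)(C)C(C)(C)C)CC[C@](C)(O)[C@H]1C[C@@H](CC/C(C)=C/C(=O)OC(=O)OCC(C)C)C(C)C(=O)O1 | intermediate
28 | (1R,3R,4S,7R,11E)-7,9-bis(tert-butyldimethylsilyloxy)-4,10-dihydroxy-9,10-seco-cembra-8(19),11-dien-16,3-olide (C15 epimers) | CC(C)(C)[Si](C)(C)OCC(=C)[C@H](O[Si](C)(C)C(C)(C)C)CC[C@](C)(O)[C@H]1C[C@@H](CC/C(C)=C/CO)C(C)C(=O)O1 | intermediate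
29 | (1R,3R,4S,7R,15S,11E)-7,9-bis(tert-butyldimethylsilyloxy)-4,10-dihydroxy-9,10-seco-cembra-8(19),11-dien-16,3-olide | CC(C)(C)[Si](C)(C)OCC(=C)[C@H](O[Si](C)(C)C(C)(C)C)CC[C@](C)(O)[C@H]1C[C@@H](CC/C(C)=C/CO)[C@H](C)C(=O)O1 | intermediate
30 | (1R,3R,4S,7R,15S,11E)-7-(tert-butyldimethylsilyloxy)-4,9,10-trihydroxy-9,10-seco-cembra-8(19),11-dien-16,3-olide | OCC(=C)[C@H](O[Si](C)(C)C(C)(C)C)CC[C@](C)(O)[C@H]1C[C@@H](CC/C(C)=C/CO)[C@H](C)C(=O)O1 | intermediate
31 | 9,10-bis(methanesulfonate) of 30 | CS(=O)(=O)OCC(=C)[C@H](O[Si](C)(C)C(C)(C)C)CC[C@](C)(O)[C@H]1C[C@@H](CC/C(C)=C/COS(C)(=O)=O)[C@H](C)C(=O)O1 | intermediate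
32 | (1R,3R,4S,7R,15S,11E)-9,10-dibromo-7-(tert-butyldimethylsilyloxy)-4-hydroxy-9,10-seco-cembra-8(19),11-dien-16,3-olide | BrCC(=C)[C@H](O[Si](C)(C)C(C)(C)C)CC[C@](C)(O)[C@H]1C[C@@H](CC/C(C)=C/CBr)[C@H](C)C(=O)O1 | intermediate
33 | bis(η3-allyl)nickel chelate of the C9–C8–C19 and C10–C11–C12 allyl units of 32 (drawn as the σ,σ-bonded nickelacycle) | C=C1C[Ni]C/C=C(\C)CC[C@@H]2C[C@@H](OC(=O)[C@H]2C)[C@@](C)(O)CC[C@H]1O[Si](C)(C)C(C)(C)C | intermediate
34 | (1R,3R,4S,7R,15S,11E)-7-(tert-butyldimethylsilyloxy)-4-hydroxycembra-8(19),11-dien-16,3-olide | C=C1CC/C=C(\C)CC[C@@H]2C[C@@H](OC(=O)[C@H]2C)[C@@](C)(O)CC[C@H]1O[Si](C)(C)C(C)(C)C | intermediate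
35 | (1R,3R,4S,7R,11S,12S,15S)-7-(tert-butyldimethylsilyloxy)-11,12-epoxy-4-hydroxycembr-8(19)-en-16,3-olide | C=C1CC[C@@H]2O[C@@]2(C)CC[C@@H]2C[C@@H](OC(=O)[C@H]2C)[C@@](C)(O)CC[C@H]1O[Si](C)(C)C(C)(C)C | intermediate
36 | (1R,3R,4S,7R,11S,12S,15S)-11,12-epoxy-4,7-dihydroxycembr-8(19)-en-16,3-olide (CNP0262409.1) | C=C1CC[C@@H]2O[C@@]2(C)CC[C@@H]2C[C@@H](OC(=O)[C@H]2C)[C@@](C)(O)CC[C@H]1O | target

**Totals and risks**

Total step count: 22. Longest linear sequence: 21 steps (1–8 and 10–22; step 9 is a one-step side branch).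

Steps most likely to fail:

1. Step 20 (nickel macrocyclisation). What may go wrong: intermolecular coupling to oligomers, reduction of a C–Br bond, and loss of the 11E geometry through syn–anti exchange of the trisubstituted allylnickel unit. Fallback, from 29 back to 34: the two allyl termini are differentiated and the same C9–C10 bond is made by alkylation of a sulfone-stabilised allyl anion. Compound 29 is converted at C10 (MsCl, Et3N; LiBr) into the C10 mono-bromide F1, which with sodium benzenesulfinate in DMF gives the C10 allyl phenyl sulfone F2. HF·pyridine frees the C9 alcohol F3, and MsCl/Et3N followed by LiBr gives the sulfonyl allylic bromide F4. LiHMDS (2.2 equiv) in THF at high dilution closes the ring by intramolecular SN2 alkylation of the C10 carbanion at C9 to the macrocyclic sulfone F5. Buffered sodium amalgam (Na2HPO4, MeOH/THF, −20 °C) removes the sulfonyl group and gives 34.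

2. Step 21 (epoxidation of the macrocycle). What may go wrong: poor or reversed facial selectivity, because the ring may expose only one face of the 11,12-olefin and override the catalyst. Fallback, from 34 back to 35: the facial sense is inverted by the two-step halohydrin route. NBS in aqueous THF at 0 °C forms the bromonium ion on the exposed face of the more nucleophilic 11,12-olefin, and water opens it anti at the tertiary C12 to give the (11R,12S)-bromohydrin F6. DBU in CH2Cl2 then closes the oxirane by SN2 displacement at C11, which places the oxygen on the face opposite to the one attacked by the electrophile and gives 35.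

3. Step 17 (C15 equilibration). What may go wrong: incomplete thermodynamic bias, the equilibrium between the C15 epimers not lying far enough on the all-equatorial side. Fallback, from 1 back to 29: C15 is fixed by reagent control before the ring is opened. Allylic metalation of 1 (n-BuLi, TMEDA), borylation (B(OMe)3) and oxidation (H2O2, NaOH) give the dienol 2-[(1R)-4-methylcyclohex-3-en-1-yl]prop-2-en-1-ol F7. MnO2 gives the enal F8, and Pinnick oxidation (NaClO2, NaH2PO4, 2-methyl-2-butene) gives the 2-substituted acrylic acid F9. Hydrogenation with Ru(OAc)2[(S)-BINAP] (H2, MeOH; ligand chosen by analogy with 2-arylacrylic acids, the antipode being equally available) reduces only the acrylic double bond and should give the (2S)-acid F10, the 15S epimer of 4. Carried through steps 3 to 16 as the 15S members of the listed epimer pairs, F10 delivers 29 directly.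

**Further compounds**

F1 | step 20 | (1R,3R,4S,7R,15S,11E)-10-bromo-7,9-bis(tert-butyldimethylsilyloxy)-4-hydroxy-9,10-seco-cembra-8(19),11-dien-16,3-olide | CC(C)(C)[Si](C)(C)OCC(=C)[C@H](O[Si](C)(C)C(C)(C)C)CC[C@](C)(O)[C@H]1C[C@@H](CC/C(C)=C/CBr)[C@H](C)C(=O)O1
F2 | step 20 | (1R,3R,4S,7R,15S,11E)-7,9-bis(tert-butyldimethylsilyloxy)-4-hydroxy-10-(phenylsulfonyl)-9,10-seco-cembra-8(19),11-dien-16,3-olide | CC(C)(C)[Si](C)(C)OCC(=C)[C@H](O[Si](C)(C)C(C)(C)C)CC[C@](C)(O)[C@H]1C[C@@H](CC/C(C)=C/CS(=O)(=O)c2ccccc2)[C@H](C)C(=O)O1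
F3 | step 20 | (1R,3R,4S,7R,15S,11E)-7-(tert-butyldimethylsilyloxy)-4,9-dihydroxy-10-(phenylsulfonyl)-9,10-seco-cembra-8(19),11-dien-16,3-olide | OCC(=C)[C@H](O[Si](C)(C)C(C)(C)C)CC[C@](C)(O)[C@H]1C[C@@H](CC/C(C)=C/CS(=O)(=O)c2ccccc2)[C@H](C)C(=O)O1
F4 | step 20 | (1R,3R,4S,7R,15S,11E)-9-bromo-7-(tert-butyldimethylsilyloxy)-4-hydroxy-10-(phenylsulfonyl)-9,10-seco-cembra-8(19),11-dien-16,3-olide | BrCC(=C)[C@H](O[Si](C)(C)C(C)(C)C)CC[C@](C)(O)[C@H]1C[C@@H](CC/C(C)=C/CS(=O)(=O)c2ccccc2)[C@H](C)C(=O)O1
F5 | step 20 | (1R,3R,4S,7R,15S,11E)-7-(tert-butyldimethylsilyloxy)-4-hydroxy-10-(phenylsulfonyl)cembra-8(19),11-dien-16,3-olide (C10 epimers) | C=C1CC(S(=O)(=O)c3ccccc3)/C=C(\C)CC[C@@H]2C[C@@H](OC(=O)[C@H]2C)[C@@](C)(O)CC[C@H]1O[Si](C)(C)C(C)(C)C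
F6 | step 21 | (1R,3R,4S,7R,11R,12S,15S)-11-bromo-7-(tert-butyldimethylsilyloxy)-4,12-dihydroxycembr-8(19)-en-16,3-olide | C=C1CC[C@@H](Br)[C@@](C)(O)CC[C@@H]2C[C@@H](OC(=O)[C@H]2C)[C@@](C)(O)CC[C@H]1O[Si](C)(C)C(C)(C)C
F7 | step 17 | 2-[(1R)-4-methylcyclohex-3-en-1-yl]prop-2-en-1-ol | CC1=CC[C@@H](CC1)C(=C)CO
F8 | step 17 | 2-[(1R)-4-methylcyclohex-3-en-1-yl]prop-2-enal | CC1=CC[C@@H](CC1)C(=C)C=O
F9 | step 17 | 2-[(1R)-4-methylcyclohex-3-en-1-yl]prop-2-enoic acid | CC1=CC[C@@H](CC1)C(=C)C(O)=O
F10 | step 17 | (2S)-2-[(1R)-4-methylcyclohex-3-en-1-yl]propanoic acid | CC1=CC[C@@H](CC1)[C@H](C)C(O)=O
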